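**Retrosynthetic overview**
- 25 ⇐ hexa-MOM ether 24 (acidic transacetalization) ⇐ thioester 17 + arylzinc 23 from bromide 21 (Fukuyama coupling). The aroyl ring has no OH ortho to its C=O, so it enters last and under neutral conditions.
- 17 ⇐ cis-fused δ-lactone 15. Its O–C(=O) bond is absent from the target. It ties O-2' of the central resorcinol ring to the acyl carbon on C4'' and is cut again by thiolate.
- 15 ⇐ flat, achiral aryl cinnamate 12 by one catalytic isomerization. A chiral isothiourea ionizes the ester, a [4+2] closes the methylcyclohexene (bonds C3''–C4'' and C5''–C6'', three stereocentres), and aryloxide rebound closes the lactone.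
- Enabling feature: O-2' is ortho both to C3' (which carries C3'') and to the chalcone C=O on C1', and the aryl on C3'' is cis to the acyl on C4''. Hence O2'–C2'–C3'–C3''–C4''–C(=O) is a latent six-membered ring, and the 2-acylaryloxide acts as leaving group, diene activator and turnover nucleophile.
- Ring order: the four benzene rings are bought, and the cyclohexene is the only skeletal ring built and the last to close (step 9). 12 ⇐ acid 3 + dienyl 2'-hydroxychalcone 10 ⇐ resacetophenone 6 (iodination, MOM, Suzuki–Miyaura, Claisen–Schmidt).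

Key step: step 9

Assumption and locants: the structure is taken exactly as written, with a 3,5-dihydroxy-4-prenylphenyl aroyl ring (no OH ortho to that ketone) and a (3''S,4''R,5''S) cyclohexene (aryl/aroyl cis, aroyl/4-hydroxyphenyl trans), so dienophile activation through a 2'-hydroxy ketone chelate is not available; primes = central ring (C1' enone C=O, O-2', C3' cyclohexenyl, O-4'), double primes = cyclohexene (C1'' methyl-bearing, C2'' =CH, C3'' aryl, C4'' aroyl, C5'' 4-hydroxyphenyl, C6'' CH2).

**Step 1**
Reactants: 1 4-hydroxybenzaldehyde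
Product: 2 4-(methoxymethoxy)benzaldehyde
Conditions: MOMCl (1.2 equiv), K2CO3, acetone, 0 °C → rt
Reagents that add atoms: chloromethyl methyl ether, COCCl
Why: Williamson-type O-alkylation of the phenoxide masks the acidic OH as a base-stable acetal for the later basic and organometallic steps.

**Step 2**
Reactants: 2 4-(methoxymethoxy)benzaldehyde
Product: 3 (E)-3-[4-(methoxymethoxy)phenyl]prop-2-enoic acid
Conditions: malonic acid, pyridine, piperidine (cat.), 90 °C; cold aq. citric acid work-up
Reagents that add atoms: malonic acid, OC(=O)CC(=O)O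
Why: Knoevenagel–Doebner condensation with decarboxylation should give the E-cinnamic acid under basic conditions that leave the MOM acetal intact.

**Step 3**
Reactants: 4 2-methylbut-1-en-3-yne
Product: 5 (E)-4,4,5,5-tetramethyl-2-(3-methylbuta-1,3-dien-1-yl)-1,3,2-dioxaborolane
Conditions: HBpin, Cp2ZrHCl (10 mol %), Et3N (10 mol %), CH2Cl2, sealed flask, rt
Reagents that add atoms: pinacolborane, CC1(C)OBOC1(C)C
Why: zirconocene-catalysed syn-hydroboration of the terminal alkyne places boron at the terminus and sets the E-alkene, while the 1,1-disubstituted alkene reacts much more slowly.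

**Step 4**
Reactants: 6 1-(2,4-dihydroxyphenyl)ethanone (resacetophenone)
Product: 7 1-(2,4-dihydroxy-3-iodophenyl)ethanone
Conditions: I2 (0.4 equiv), HIO3 (0.2 equiv), EtOH/H2O, rt
Reagents that add atoms: iodine, II; iodic acid, OI(=O)=O
Why: oxidative electrophilic aromatic iodination goes to C3, the position ortho to both hydroxyl groups, and consumes all the iodine.

**Step 5**
Reactants: 7 1-(2,4-dihydroxy-3-iodophenyl)ethanone
Product: 8 1-[2-hydroxy-3-iodo-4-(methoxymethoxy)phenyl]ethanone
Conditions: MOMCl (1.1 equiv), K2CO3, acetone, rt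
Reagents that add atoms: chloromethyl methyl ether, COCCl
Why: selective Williamson-type O-alkylation, because the 2-OH is held in a hydrogen bond to the acetyl C=O and only the 4-OH is alkylated under mild base.

**Step 6**
Reactants: 8 1-[2-hydroxy-3-iodo-4-(methoxymethoxy)phenyl]ethanone; 5 (E)-dienyl pinacol boronate
Product: 9 1-{2-hydroxy-4-(methoxymethoxy)-3-[(1E)-3-methylbuta-1,3-dien-1-yl]phenyl}ethanone
Conditions: Pd(dppf)Cl2 (5 mol %), K2CO3, 1,4-dioxane/H2O, 70 °C; neutral work-up
Reagents that add atoms: none
Why: Suzuki–Miyaura coupling of the aryl iodide with the alkenyl boronate proceeds with retention of the E geometry and tolerates the free chelated phenol and the ketone.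

**Step 7**
Reactants: 9 dienyl 2-hydroxyacetophenone; 2 4-(methoxymethoxy)benzaldehyde
Product: 10 (E)-1-{2-hydroxy-4-(methoxymethoxy)-3-[(1E)-3-methylbuta-1,3-dien-1-yl]phenyl}-3-[4-(methoxymethoxy)phenyl]prop-2-en-1-one
Conditions: KOH, EtOH, rt; aq. NH4Cl to about pH 7
Reagents that add atoms: none
Why: Claisen–Schmidt condensation with E1cB loss of water gives the E-enone, the diene is inert to base, and the neutral work-up avoids acid-induced closure of the ortho-hydroxy diene to a chromene.

**Step 8**
Reactants: 3 (E)-3-[4-(methoxymethoxy)phenyl]prop-2-enoic acid; 10 dienyl 2'-hydroxychalcone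
Product: 12 3-(methoxymethoxy)-6-{(E)-3-[4-(methoxymethoxy)phenyl]prop-2-enoyl}-2-[(1E)-3-methylbuta-1,3-dien-1-yl]phenyl (E)-3-[4-(methoxymethoxy)phenyl]prop-2-enoate (tethered triene), via acid chloride 11 (not isolated)
Conditions: 3, 1-chloro-N,N,2-trimethylprop-1-en-1-amine, CH2Cl2, 0 °C; then 10, Et3N, CH2Cl2, 0 °C → rt
Reagents that add atoms: 1-chloro-N,N,2-trimethylprop-1-en-1-amine, CC(C)=C(Cl)N(C)C (supplies the chlorine of 11 only)
Why: neutral acid chloride formation spares the MOM group, and base-mediated O-acylation of the only free phenol without a nucleophilic catalyst keeps an achiral Lewis base from starting the cascade of step 9.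

**Step 9**
Reactants: 12 tethered triene (aryl cinnamate)
Product: 15 (6aR,7S,10aS)-1-(methoxymethoxy)-7-[4-(methoxymethoxy)phenyl]-4-{(E)-3-[4-(methoxymethoxy)phenyl]prop-2-enoyl}-9-methyl-6a,7,8,10a-tetrahydro-6H-benzo[c]chromen-6-one (cis-fused lactone), via acyl isothiouronium aryloxide ion pair 13 (not isolated), via cycloadduct zwitterion 14 (not isolated)
Conditions: (2R,3S)-HyperBTM (20 mol %), 4 Å MS, CH2Cl2 (0.05 M), rt
Reagents that add atoms: (2R,3S)-HyperBTM, CC(C)[C@H]1CN2c3ccccc3SC2=N[C@H]1c1ccccc1 (catalyst, bound in 13 and 14 and released unchanged with 15)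
Why: Proposed new method: the Lewis-basic nitrogen of the isothiourea attacks the activated 2-acylaryl ester of 12 and expels the aryloxide, so that ion pair 13 holds a LUMO-lowered dienophile (the α,β-unsaturated acyl isothiouronium) next to a HOMO-raised diene (the dienyl arene as its ortho-phenoxide). An asynchronous endo [4+2] cycloaddition, in which the bond from the diene CH2 terminus to the cinnamoyl β-carbon runs ahead of the bond from the benzylic diene carbon to the α-carbon, closes the methylcyclohexene and gives 14, whose phenoxide then closes the temporary δ-lactone by 6-exo-trig acyl substitution and frees the catalyst. The closest known reaction types are the Diels–Alder/lactonization organocascade of α,β-unsaturated acylammonium salts with hydroxy-substituted silyloxydienes and the aryloxide-rebound mode of isothiourea catalysis with α,β-unsaturated aryl esters; new is that one aryloxide serves as leaving group, diene activator and turnover nucleophile and that the diene is a plain 1-aryl-3-methylbutadiene. C5'' is controlled by the catalyst, since the 1,5-O···S contact fixes the s-cis acyl isothiouronium in the catalyst plane and the pseudoaxial phenyl group covers one face, which for the (2R,3S) antipode should leave open the face leading to 5''S; the trans relation C4''/C5'' follows from suprafacial addition to the E-cinnamoyl unit, and the cis relation C3''/C4'' from the E-diene in the endo mode, which the Coulomb contact between phenoxide oxygen and cationic acyl unit favours. The step needs chemoselectivity between two enone-type C=C bonds, secured because only the ester can be ionized; regioselectivity, secured by the matching 1-aryl and 3-methyl directing effects and the ion-pair contact; and suppression of the usual phenoxide Michael/lactonization [3+3] path, secured because both carbons ortho to the phenoxide oxygen are substituted, while O-reacylation only returns 12. The uncatalysed intramolecular cycloaddition of 12 should need a much higher temperature, so no racemic background is expected at room temperature.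

**Step 10**
Reactants: 15 cis-fused lactone
Product: 17 S-ethyl (1R,2S,6S)-2-{2,6-bis(methoxymethoxy)-3-[(E)-3-[4-(methoxymethoxy)phenyl]prop-2-enoyl]phenyl}-6-[4-(methoxymethoxy)phenyl]-4-methylcyclohex-3-ene-1-carbothioate, via sodium phenoxide thioester 16 (not isolated)
Conditions: NaSEt (1.05 equiv), THF/DMF, −20 °C; then MOMCl (1.5 equiv), −20 °C → rt
Reagents that add atoms: sodium ethanethiolate, CC[S-].[Na+]; chloromethyl methyl ether, COCCl
Why: transthioesterification of the activated aryl lactone by the weakly basic thiolate, followed by Williamson-type capping of the released phenoxide in the same flask, blocks re-lactonization, leaves the α-stereocentre untouched, and keeps thia-Michael addition to the chalcone reversible because the aprotic medium offers no proton to complete it.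

**Step 11**
Reactants: 18 5-bromobenzene-1,3-diol
Product: 19 1-bromo-3,5-bis(methoxymethoxy)benzene
Conditions: MOMCl (2.5 equiv), K2CO3, acetone, rt
Reagents that add atoms: chloromethyl methyl ether, COCCl
Why: twofold Williamson-type O-alkylation installs two acetals that protect the phenols and direct the metalation of step 12.

**Step 12**
Reactants: 19 1-bromo-3,5-bis(methoxymethoxy)benzene
Product: 21 5-bromo-1,3-bis(methoxymethoxy)-2-(3-methylbut-2-en-1-yl)benzene, via 2-lithioarene 20 (not isolated)
Conditions: LDA (1.2 equiv), THF, −78 °C; prenyl bromide, −78 °C → rt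
Reagents that add atoms: lithium diisopropylamide, [Li+].CC(C)[N-]C(C)C (lithium of 20); 1-bromo-3-methylbut-2-ene, CC(C)=CCBr
Why: directed ortho-metalation with an amide base, which does not exchange bromine, removes the proton flanked by both OMOM groups, and the aryllithium, para to bromine and so unable to form an aryne, is allylated by SN2 displacement.

**Step 13**
Reactants: 21 prenylated aryl bromide; 17 S-ethyl thioester
Product: 24 [(1R,2S,6S)-2-{2,6-bis(methoxymethoxy)-3-[(E)-3-[4-(methoxymethoxy)phenyl]prop-2-enoyl]phenyl}-6-[4-(methoxymethoxy)phenyl]-4-methylcyclohex-3-en-1-yl][3,5-bis(methoxymethoxy)-4-(3-methylbut-2-en-1-yl)phenyl]methanone, via aryllithium 22 (not isolated), via arylzinc chloride 23 (not isolated)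
Conditions: 21, n-BuLi, THF, −78 °C; ZnCl2 (THF), −78 °C → rt; then 17, PdCl2(PPh3)2 (5 mol %), THF/toluene, rt
Reagents that add atoms: n-butyllithium, [Li]CCCC (lithium of 22); zinc chloride, [Zn+2].[Cl-].[Cl-] (ZnCl of 23)
Why: bromine–lithium exchange, transmetalation to zinc and Fukuyama coupling form the aryl ketone under neutral conditions in which the arylzinc halide adds neither to the chalcone enone nor to the new ketone and the α-stereocentre is not enolized.

**Step 14**
Reactants: 24 hexa-MOM ether
Product: 25 [(1R,2S,6S)-2-{2,6-dihydroxy-3-[(E)-3-(4-hydroxyphenyl)prop-2-enoyl]phenyl}-6-(4-hydroxyphenyl)-4-methylcyclohex-3-en-1-yl][3,5-dihydroxy-4-(3-methylbut-2-en-1-yl)phenyl]methanone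
Conditions: HCl (3 M aq.), MeOH/THF, 40 °C, stopped at full conversion
Reagents that add atoms: none
Why: acid-catalysed transacetalization to methanol removes all six aryl MOM groups under conditions commonly used for prenylated polyphenolic chalcones, and no stereocentre is involved.

**Compound list**
1 | 4-hydroxybenzaldehyde | O=Cc1ccc(O)cc1 | starting material
2 | 4-(methoxymethoxy)benzaldehyde | COCOc1ccc(C=O)cc1 | intermediate
3 | (E)-3-[4-(methoxymethoxy)phenyl]prop-2-enoic acid | COCOc1ccc(/C=C/C(=O)O)cc1 | intermediate
4 | 2-methylbut-1-en-3-yne | C=C(C)C#C | starting material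
5 | (E)-4,4,5,5-tetramethyl-2-(3-methylbuta-1,3-dien-1-yl)-1,3,2-dioxaborolane | C=C(C)/C=C/B1OC(C)(C)C(C)(C)O1 | intermediate
6 | 1-(2,4-dihydroxyphenyl)ethanone | CC(=O)c1ccc(O)cc1O | starting material
7 | 1-(2,4-dihydroxy-3-iodophenyl)ethanone | CC(=O)c1ccc(O)c(I)c1O | intermediate
8 | 1-[2-hydroxy-3-iodo-4-(methoxymethoxy)phenyl]ethanone | CC(=O)c1ccc(OCOC)c(I)c1O | intermediate
9 | 1-{2-hydroxy-4-(methoxymethoxy)-3-[(1E)-3-methylbuta-1,3-dien-1-yl]phenyl}ethanone | CC(=O)c1ccc(OCOC)c(/C=C/C(C)=C)c1O | intermediate
10 | dienyl 2'-hydroxychalcone (product of step 7) | COCOc1ccc(/C=C/C(=O)c2ccc(OCOC)c(/C=C/C(C)=C)c2O)cc1 | intermediate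
11 | (E)-3-[4-(methoxymethoxy)phenyl]prop-2-enoyl chloride (not isolated) | COCOc1ccc(/C=C/C(=O)Cl)cc1 | intermediate
12 | tethered triene, aryl cinnamate of 10 at O-2' | C=C(C)/C=C/c1c(OC(=O)/C=C/c2ccc(OCOC)cc2)c(C(=O)/C=C/c2ccc(OCOC)cc2)ccc1OCOC | intermediate
13 | ion pair of the N-cinnamoyl (2R,3S)-HyperBTM cation and the 2-acyl-6-dienyl aryloxide (not isolated) | CC(C)[C@H]1CN2c3ccccc3SC2=[N+](C(=O)/C=C/c2ccc(OCOC)cc2)[C@H]1c1ccccc1.C=C(C)/C=C/c1c([O-])c(C(=O)/C=C/c2ccc(OCOC)cc2)ccc1OCOC | intermediate
14 | cycloadduct zwitterion, cyclohexenecarbonyl isothiouronium with free phenoxide (not isolated) | CC(C)[C@H]1CN2c3ccccc3SC2=[N+](C(=O)[C@H]2[C@@H](c3c([O-])c(C(=O)/C=C/c4ccc(OCOC)cc4)ccc3OCOC)C=C(C)C[C@@H]2c2ccc(OCOC)cc2)[C@H]1c1ccccc1 | intermediate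
15 | (6aR,7S,10aS) cis-fused tetrahydrobenzo[c]chromen-6-one lactone | O=C1[C@H]2[C@@H](c3c(O1)c(C(=O)/C=C/c4ccc(OCOC)cc4)ccc3OCOC)C=C(C)C[C@@H]2c2ccc(OCOC)cc2 | intermediate
16 | sodium 2'-phenoxide of the S-ethyl thioester (not isolated) | CCSC(=O)[C@H]2[C@@H](c3c([O-])c(C(=O)/C=C/c4ccc(OCOC)cc4)ccc3OCOC)C=C(C)C[C@@H]2c2ccc(OCOC)cc2.[Na+] | intermediate
17 | S-ethyl (1R,2S,6S)-cyclohexenecarbothioate, all phenols as MOM ethers | CCSC(=O)[C@H]2[C@@H](c3c(OCOC)c(C(=O)/C=C/c4ccc(OCOC)cc4)ccc3OCOC)C=C(C)C[C@@H]2c2ccc(OCOC)cc2 | intermediate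
18 | 5-bromobenzene-1,3-diol | Oc1cc(O)cc(Br)c1 | starting material
19 | 1-bromo-3,5-bis(methoxymethoxy)benzene | COCOc1cc(Br)cc(OCOC)c1 | intermediate
20 | 4-bromo-2,6-bis(methoxymethoxy)phenyllithium (not isolated) | [Li]c1c(OCOC)cc(Br)cc1OCOC | intermediate
21 | 5-bromo-1,3-bis(methoxymethoxy)-2-(3-methylbut-2-en-1-yl)benzene | CC(C)=CCc1c(OCOC)cc(Br)cc1OCOC | intermediate
22 | 3,5-bis(methoxymethoxy)-4-prenylphenyllithium (not isolated) | CC(C)=CCc1c(OCOC)cc([Li])cc1OCOC | intermediate
23 | 3,5-bis(methoxymethoxy)-4-prenylphenylzinc chloride (not isolated) | CC(C)=CCc1c(OCOC)cc([Zn]Cl)cc1OCOC | intermediate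
24 | hexa-MOM ether of the target | CC(C)=CCc1c(OCOC)cc(C(=O)[C@H]2[C@@H](c3c(OCOC)c(C(=O)/C=C/c4ccc(OCOC)cc4)ccc3OCOC)C=C(C)C[C@@H]2c2ccc(OCOC)cc2)cc1OCOC | intermediate
25 | [(1R,2S,6S)-2-{2,6-dihydroxy-3-[(E)-3-(4-hydroxyphenyl)prop-2-enoyl]phenyl}-6-(4-hydroxyphenyl)-4-methylcyclohex-3-en-1-yl][3,5-dihydroxy-4-(3-methylbut-2-en-1-yl)phenyl]methanone | CC(C)=CCc1c(O)cc(C(=O)[C@H]2[C@@H](c3c(O)ccc(C(=O)/C=C/c4ccc(O)cc4)c3O)C=C(C)C[C@@H]2c2ccc(O)cc2)cc1O | target

Total step count: 14. Longest linear sequence: 9 steps (4, 5, 6, 7, 8, 9, 10, 13, 14, from resacetophenone 6).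

**Steps most likely to fail**

**1. Step 9 (Proposed new method).**
- What may go wrong: ionization of the aryl ester may lie too far on the ester side, the cycloaddition inside the ion pair may be too slow for turnover, or facial or endo control may be poor. If only the sense of induction is opposite to the model, the (2S,3R) catalyst is used instead.
- Fallback (known chemistry): it sets out from 12 and comes back at 15. Heating 12 in dilute toluene with BHT in a sealed tube at about 160 °C should bring about the thermal intramolecular Diels–Alder reaction of the ester-tethered triene. The short aryl ester tether fixes the regiochemistry, and the endo mode leads to the cis-fused lactone as the racemate, that is 15 together with the mirror-image lactone F1. Preparative chromatography on a chiral stationary phase separates the two, and 15 goes on to step 10.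

**2. Step 10.**
- What may go wrong: re-closure of the lactone may compete with capping of the hindered, chelating phenoxide, thiolate may be lost to the alkylating agent, and thiolate may add to the chalcone.
- Fallback: it sets out from 15 and 21, comes back at 25, and makes steps 10 and 13 unnecessary. Bromide 21 is converted by n-BuLi, B(OiPr)3 and aqueous NH4Cl into 3,5-bis(methoxymethoxy)-4-prenylphenylboronic acid F2. A Pd–NHC-catalysed acyl C–O Suzuki–Miyaura coupling of the aryl ester 15 with the boronic acid ([Pd(IPr)(cinnamyl)Cl], K3PO4, THF, 40–60 °C) should open the lactone directly to the penta-MOM 2'-hydroxy ketone F3. Its phenol needs no capping because a ketone cannot re-lactonize. The conditions of step 14 then give 25.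

**3. Step 14.**
- What may go wrong: acid-induced cyclization of the prenyl group onto a flanking phenol, chalcone-to-flavanone isomerization, hemiketalization with loss of water, or acid-catalysed enolization next to the aroyl group during the slow removal of six acetals.
- Fallback: it sets out from 24 and comes back at 25. It replaces Brønsted acid cleavage by silyl exchange. TMSOTf and 2,2'-bipyridyl in MeCN at 0 °C should convert every aryl MOM ether into the aryl silyl ether and give the hexakis(trimethylsilyl) ether F4. This is hydrolysed with water at neutral pH in the same flask to 25.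

**Further compounds**
F1 | step 9 | (6aS,7R,10aR) mirror-image lactone (ent-15) | O=C1[C@@H]2[C@H](c3c(O1)c(C(=O)/C=C/c4ccc(OCOC)cc4)ccc3OCOC)C=C(C)C[C@H]2c2ccc(OCOC)cc2
F2 | step 10 | 3,5-bis(methoxymethoxy)-4-(3-methylbut-2-en-1-yl)phenylboronic acid | CC(C)=CCc1c(OCOC)cc(B(O)O)cc1OCOC
F3 | step 10 | penta-MOM 2'-hydroxy ketone | CC(C)=CCc1c(OCOC)cc(C(=O)[C@H]2[C@@H](c3c(O)c(C(=O)/C=C/c4ccc(OCOC)cc4)ccc3OCOC)C=C(C)C[C@@H]2c2ccc(OCOC)cc2)cc1OCOC
F4 | step 14 | hexakis(trimethylsilyl) ether of 25 | CC(C)=CCc1c(O[Si](C)(C)C)cc(C(=O)[C@H]2[C@@H](c3c(O[Si](C)(C)C)c(C(=O)/C=C/c4ccc(O[Si](C)(C)C)cc4)ccc3O[Si](C)(C)C)C=C(C)C[C@@H]2c2ccc(O[Si](C)(C)C)cc2)cc1O[Si](C)(C)C
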